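All runs were computed with constants of no real substance; scatter was added.

I had no constants, so I read one rate from the earlier runs.

all flasks: free catalyst 18 µM

|  | substrate | coupling partner | temperature | remark | time |
|---|---|---|---|---|---|
| gamma | 0.0090 M | 0.036 M (in portions, 2) | 85 °C | run made earlier; portions every 80 s |  |
| delta | 0.036 M | 0.036 M (in portions, 2) | 100 °C | run made earlier; portions every 80 s |  |
| dusk | 0.018 M | 0.0360 M (in portions, 2) | 100 °C | the portions of coupling partner follow each other after 80 s, the first at the start | 2.5 min |
| winter | 0.018 M | 0.0360 M | 100 °C | everything together at the start | 0.80 min |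

- gamma (time / min: product / %, substrate / %): 0.333: 0, 98; 0.667: 6, 93; 2.00: 19, 81; 4.00: 38, 68
- delta (time / s: product / %, substrate / %): 15.0: 3, 97; 40.0: 8, 91; 80.0: 14, 81; 120: 26, 73

(scatter of a reading: 2 percentage points)

* which of the two ends with the higher amount of product, in percent of the substrate charged ("neither" if they lie within 2 percentage points) (dusk / winter / neither)
* product at the end, in percent of the substrate charged, dusk
* product at the end, in percent of the substrate charged, winter

In the delta run product stood at 14 % at 80.0 s, while c(substrate) began at 0.036 M. That reading carries a scatter of 2 percentage points. I divided the product made by the catalyst and the time. I kept 3.50 s⁻¹ as the turnover frequency, the turns of one catalyst per second.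

From it I built a ladder of times. One turn took 0.286 s, far shorter than the 80 s between portions. So I expected the catalyst forms to keep pace with each portion. The next rung was the substrate charge of dusk and winter, which equalled 4.76 min of steady turning. Both end times lay below that, so I expected substrate to remain in both flasks.

Dividing each end time by this rung gave 16.8 % for winter and 52.5 % for dusk, so I expected dusk to end higher. Dusk and winter each began with half the substrate of delta, where I had read the rate, so I held both figures as the high side.

The forecast named dusk, with 60 % for dusk, above my figure, and 20 % for winter: “Dusk wins mainly because it runs longer”.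

The flasks gave 38.9 % for dusk and 15.5 % for winter, so dusk ended higher.

    substrate + catalyst intermediate A ⇌ catalyst intermediate B (K = 36.0 M⁻¹, k = 243 M⁻¹ s⁻¹, Ea = 56.0 kJ mol⁻¹, ΔH = 5.00 kJ mol⁻¹)
    coupling partner + free catalyst → catalyst intermediate A (k = 581 M⁻¹ s⁻¹, Ea = 54.0 kJ mol⁻¹)
    catalyst intermediate B ⇌ catalyst intermediate C (K = 75.0, k = 294 s⁻¹, Ea = 63.0 kJ mol⁻¹, ΔH = −56.0 kJ mol⁻¹)
    catalyst intermediate C → free catalyst + product (k = 695 s⁻¹, Ea = 81.0 kJ mol⁻¹)
    (constants at 100 °C)

In winter at 0.800 min, catalyst intermediate A was made 1.00 times as fast as it was used up. It held 83.0 % of the catalyst, the resting state, against 15.5 % free catalyst. Averaged over its whole run and per catalyst charged, the winter product corresponds to 3.23 s⁻¹, and the dusk product to 2.59 s⁻¹, lower than winter and than my reading of 3.50 s⁻¹. For a winter flask with 4.5 × 10⁻⁵ M of free catalyst, my frequency gave 42.0 %. That flask made 34.8 %, which is 2.90 s⁻¹.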